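**Retrosynthetic overview**
- The carboxylic acid of the target is taken back to the ring-B aldehyde of a depside aldehyde (chlorite oxidation as the last step).
- Key disconnection: the depside ester C(acyl)–O bond, made by a dehydrogenative coupling of a ring-A salicylaldehyde with a ring-B phenol.
- The ring-A salicylaldehyde comes from 5-propylresorcinol by formylation and selective 4-O-methylation.
- The ring-B phenol comes from 1,3-dimethoxy-5-pentylbenzene by formylation and para-selective O-demethylation.
- No ring is formed: both benzene rings are bought intact.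

Assumption: the target has no stereocentre, so there is no enantiomer to select, and the route delivers the one achiral compound.

**Step 1**
Reactants: 1 5-propylbenzene-1,3-diol (5-propylresorcinol)
Product: 3 2,4-dihydroxy-6-propylbenzaldehyde, via aryl iminium dichlorophosphate 2 (not isolated)
Conditions: POCl3 (1.2 equiv), DMF, 0 °C to rt; then H2O, 50 °C
Reagents that add atoms: N,N-dimethylformamide, CN(C)C=O (formyl carbon); water, O (carbonyl oxygen)
Why: Vilsmeier–Haack formylation; the chloroiminium ion attacks the position para to one OH and ortho to the other (the two such positions are equivalent by symmetry) rather than the more hindered position between the two OH groups, and water hydrolyses iminium 2 to the aldehyde.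

**Step 2**
Reactants: 3 2,4-dihydroxy-6-propylbenzaldehyde
Product: 4 2-hydroxy-4-methoxy-6-propylbenzaldehyde
Conditions: MeI (1.05 equiv), K2CO3 (1.0 equiv), acetone, rt
Reagents that add atoms: iodomethane, CI
Why: Williamson ether synthesis; the 2-OH is held in a hydrogen bond to the formyl oxygen and is much less nucleophilic, so the more acidic, free 4-OH is methylated selectively.

**Step 3**
Reactants: 5 1,3-dimethoxy-5-pentylbenzene (olivetol dimethyl ether)
Product: 7 2,4-dimethoxy-6-pentylbenzaldehyde, via aryl iminium dichlorophosphate 6 (not isolated)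
Conditions: POCl3 (1.5 equiv), DMF, 0 °C to 80 °C; then H2O, 50 °C
Reagents that add atoms: N,N-dimethylformamide, CN(C)C=O (formyl carbon); water, O (carbonyl oxygen)
Why: Vilsmeier–Haack formylation of a symmetric arene; attack occurs para to one OMe and ortho to the other (two equivalent positions), not at the doubly flanked position between the two OMe groups, so a single aldehyde results after hydrolysis of iminium 6.

**Step 4**
Reactants: 7 2,4-dimethoxy-6-pentylbenzaldehyde
Product: 8 4-hydroxy-2-methoxy-6-pentylbenzaldehyde
Conditions: NaSEt (2.5 equiv), DMF, 100 °C; then 1 M HCl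
Reagents that add atoms: none
Why: Nucleophilic (SN2) aryl methyl ether cleavage by thiolate; the methyl of the OMe para to the formyl group is attacked because the 4-oxidobenzaldehyde (a vinylogous carboxylate) is the better leaving group and that methyl is the less hindered, the opposite of the ortho selectivity of chelating Lewis acids, and the phenoxide formed deactivates the ring against a second cleavage.

**Step 5**
Reactants: 4 2-hydroxy-4-methoxy-6-propylbenzaldehyde; 8 4-hydroxy-2-methoxy-6-pentylbenzaldehyde
Product: 9 4-formyl-3-methoxy-5-pentylphenyl 2-hydroxy-4-methoxy-6-propylbenzoate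
Conditions: 4 (1.0 equiv), 8 (1.2 equiv), [Cp*RhCl2]2 (2.5 mol %), AgSbF6 (10 mol %), Cu(OAc)2 (20 mol %), CsO2CCMe3 (30 mol %), O2 (1 atm), 4 Å MS, PhCl, 60 °C
Reagents that add atoms: none
Why: Proposed new method: chelation-assisted dehydrogenative formyl C–H aryloxylation — the phenoxide of 4 binds Cp*Rh (trivalent rhodium) and delivers it to the formyl C–H bond by carboxylate-assisted metalation, giving the five-membered aroyl–rhodium chelate that is the established intermediate of salicylaldehyde/alkyne chromone annulations and formyl C–H amidations; the acidic, unhindered phenol 8 exchanges onto rhodium as its phenoxide, and C(acyl)–O bond formation (reductive elimination, or phenoxide attack on the acyl ligand as in the alcoholysis step of oxidative alkoxycarbonylation) releases depside ester 9 and monovalent rhodium, which Cu(OAc)2 (divalent copper) and O2 return to trivalent rhodium with water as the only co-product; the formyl group of 8 has no ortho-OH to direct metalation, so only the aldehyde of 4 is oxidised; closest known reaction types are rhodium-catalysed chelation-assisted aldehyde C–H functionalisation of salicylaldehydes and metal–acyl alcoholysis in oxidative carbonylation.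

**Step 6**
Reactants: 9 4-formyl-3-methoxy-5-pentylphenyl 2-hydroxy-4-methoxy-6-propylbenzoate
Product: 10 4-[(2-hydroxy-4-methoxy-6-propylbenzoyl)oxy]-2-methoxy-6-pentylbenzoic acid
Conditions: NaClO2 (3 equiv), NaH2PO4 (3 equiv), 2-methyl-2-butene (20 equiv), t-BuOH/THF/H2O, 0 °C to rt
Reagents that add atoms: sodium chlorite (NaClO2), [Na+].[O-]Cl=O
Why: Pinnick (Lindgren–Kraus) oxidation; chlorous acid converts the hindered aryl aldehyde into the acid at about pH 4, where the aryl ester is stable, and the excess alkene traps hypochlorous acid before it can chlorinate the electron-rich phenol ring A.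

**Compound list**
1 | 5-propylbenzene-1,3-diol (5-propylresorcinol, divarinol) | CCCc1cc(O)cc(O)c1 | starting material
2 | N-[(2,4-dihydroxy-6-propylphenyl)methylidene]-N-methylmethanaminium dichlorophosphate (Vilsmeier aryl iminium salt, not isolated) | CCCc1cc(O)cc(O)c1C=[N+](C)C.[O-]P(=O)(Cl)Cl | intermediate
3 | 2,4-dihydroxy-6-propylbenzaldehyde | CCCc1cc(O)cc(O)c1C=O | intermediate
4 | 2-hydroxy-4-methoxy-6-propylbenzaldehyde | CCCc1cc(OC)cc(O)c1C=O | intermediate
5 | 1,3-dimethoxy-5-pentylbenzene (olivetol dimethyl ether) | CCCCCc1cc(OC)cc(OC)c1 | starting material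
6 | N-[(2,4-dimethoxy-6-pentylphenyl)methylidene]-N-methylmethanaminium dichlorophosphate (Vilsmeier aryl iminium salt, not isolated) | CCCCCc1cc(OC)cc(OC)c1C=[N+](C)C.[O-]P(=O)(Cl)Cl | intermediate
7 | 2,4-dimethoxy-6-pentylbenzaldehyde | CCCCCc1cc(OC)cc(OC)c1C=O | intermediate
8 | 4-hydroxy-2-methoxy-6-pentylbenzaldehyde | CCCCCc1cc(O)cc(OC)c1C=O | intermediate
9 | 4-formyl-3-methoxy-5-pentylphenyl 2-hydroxy-4-methoxy-6-propylbenzoate | CCCCCc1cc(OC(=O)c2c(O)cc(OC)cc2CCC)cc(OC)c1C=O | intermediate
10 | 4-[(2-hydroxy-4-methoxy-6-propylbenzoyl)oxy]-2-methoxy-6-pentylbenzoic acid | CCCCCc1cc(OC(=O)c2c(O)cc(OC)cc2CCC)cc(OC)c1C(=O)O | target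

**Total step count:** 6 (two 2-step branches, coupling, oxidation).
**Longest linear sequence:** 4 steps (1 → 3 → 4 → 9 → 10, or 5 → 7 → 8 → 9 → 10).

**Three steps most likely to fail**

Step 5 (the proposed new coupling). The aroyl–rhodium chelate may lose CO or be hydrolysed to the acid faster than it forms the C(acyl)–O bond, and copper may sequester the salicylaldehyde. Fallback with known chemistry, setting out from 4 and coming back at 9: chlorite oxidation of 4 (NaClO2, NaH2PO4, 2-methyl-2-butene) gives 2-hydroxy-4-methoxy-6-propylbenzoic acid F1. Trifluoroacetic anhydride in toluene at rt converts it in the flask into 2-hydroxy-4-methoxy-6-propylbenzoic trifluoroacetic anhydride F2, which acylates the unhindered 4-OH of 8 to give 9 (the classical depside esterification, which tolerates the chelated ortho-OH). This costs one extra step.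

Step 4 (regioselective demethylation). The thiolate may add to the aldehyde, or ortho cleavage may compete and give the 2-hydroxy-4-methoxy isomer. Fallback setting out from 7 and coming back at 8: BBr3 (CH2Cl2, −78 °C to rt) removes both methyl groups to give 2,4-dihydroxy-6-pentylbenzaldehyde F3. BnBr/KHCO3 in MeCN benzylates only the non-chelated 4-OH to give 4-(benzyloxy)-2-hydroxy-6-pentylbenzaldehyde F4. MeI/K2CO3 in DMF then methylates the chelated 2-OH to give 4-(benzyloxy)-2-methoxy-6-pentylbenzaldehyde F5, and hydrogenolysis (H2, 1 atm, Pd/C, EtOAc) frees the 4-OH to give 8. Regiochemistry is then fixed by protecting-group order instead of by leaving-group ability.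

Step 6 (late chlorite oxidation). Ring A of 9 is an electron-rich free phenol and may be chlorinated, and the hindered aldehyde may react slowly. Fallback setting out from 8 (with 4 as the source of the acid partner) and coming back at 10, in which ring B is oxidised before ring A is attached: chlorite oxidation of 8 gives 4-hydroxy-2-methoxy-6-pentylbenzoic acid F6. BnBr/KHCO3 in DMF alkylates only the carboxylate to give benzyl 4-hydroxy-2-methoxy-6-pentylbenzoate F7. 2-Hydroxy-4-methoxy-6-propylbenzoic acid F1 (from 4 as above) is condensed with F7 through its mixed anhydride 2-hydroxy-4-methoxy-6-propylbenzoic trifluoroacetic anhydride F2 (TFAA, toluene, rt) to give benzyl 4-[(2-hydroxy-4-methoxy-6-propylbenzoyl)oxy]-2-methoxy-6-pentylbenzoate F8. Hydrogenolysis (H2, Pd/C, EtOAc) of the benzyl ester then gives 10 directly.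

**Further compounds**
F1 | step 5 | 2-hydroxy-4-methoxy-6-propylbenzoic acid | CCCc1cc(OC)cc(O)c1C(=O)O
F2 | step 5 | 2-hydroxy-4-methoxy-6-propylbenzoic trifluoroacetic anhydride | CCCc1cc(OC)cc(O)c1C(=O)OC(=O)C(F)(F)F
F3 | step 4 | 2,4-dihydroxy-6-pentylbenzaldehyde | CCCCCc1cc(O)cc(O)c1C=O
F4 | step 4 | 4-(benzyloxy)-2-hydroxy-6-pentylbenzaldehyde | CCCCCc1cc(OCc2ccccc2)cc(O)c1C=O
F5 | step 4 | 4-(benzyloxy)-2-methoxy-6-pentylbenzaldehyde | CCCCCc1cc(OCc2ccccc2)cc(OC)c1C=O
F6 | step 6 | 4-hydroxy-2-methoxy-6-pentylbenzoic acid | CCCCCc1cc(O)cc(OC)c1C(=O)O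
F7 | step 6 | benzyl 4-hydroxy-2-methoxy-6-pentylbenzoate | CCCCCc1cc(O)cc(OC)c1C(=O)OCc2ccccc2
F8 | step 6 | benzyl 4-[(2-hydroxy-4-methoxy-6-propylbenzoyl)oxy]-2-methoxy-6-pentylbenzoate | CCCCCc1cc(OC(=O)c2c(O)cc(OC)cc2CCC)cc(OC)c1C(=O)OCc3ccccc3
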